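**Plan**

- Target 18 (8,3'-dihydroxy-6,7,4',5'-tetramethoxyflavone) is achiral. The retrosynthesis first removes two MOM ethers, then cuts ring C at C3–C4, then C2=C3 (ester methylenation), C4–C4a (formylation of an aryl bromide) and O1–C2 (esterification).
- Enabling feature: C4 is an aroyl carbon on C4a of ring A, and C3 is the CH2 terminus of the O1–C2(ring B)=C3 enol ether held ortho to it through C8a–O1. An acyl radical at C4 can add to C3 and leave a C2 radical stabilized by O1 and ring B, one oxidation away from the pyranone.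
- Forward: ring A phenol 5 (three steps from 1) and ring B acid 8 (one step from 6) are joined as ester 9 (O1–C2), methylenated (C2=C3) and formylated (C4). Ring C, the only ring made, closes in step 8, and acid then frees the phenols.
- Stereochemistry: none to set; the target has no stereocentre and no stereogenic double bond.

Key step: step 8

Remark 1: ring A needs four adjacent oxygens (O1, 8-OH, 7-OMe, 6-OMe). Aldehyde 1 carries three; Baeyer–Villiger oxidation turns its formyl group into the fourth (the future O1), and the C4 carbon is then placed ortho to that oxygen.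

Remark 2: MOM ethers protect 8-OH and 3'-OH. Unlike a silyl group they cannot migrate to the neighbouring free phenol in 4 and 5, they tolerate the titanium and lithium reagents, and they offer no benzylic C–H to the abstracting radical in step 8.

**Route**

Step 1
Reactants: 1 2-hydroxy-3,4-dimethoxybenzaldehyde
Product: 2 3,4-dimethoxy-2-(methoxymethoxy)benzaldehyde
Conditions: MOMCl, i-Pr2NEt, CH2Cl2, 0 °C to rt
Reagents that add atoms: chloromethyl methyl ether (MOMCl), COCCl
Why: Williamson-type O-alkylation of the phenoxide with the reactive α-chloro ether should give an acetal ether that stays on the future O8 through all later steps.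

Step 2
Reactants: 2 3,4-dimethoxy-2-(methoxymethoxy)benzaldehyde
Product: 4 3,4-dimethoxy-2-(methoxymethoxy)phenol, via aryl formate 3 (not isolated)
Conditions: mCPBA, CH2Cl2, 0 °C to rt; then K2CO3 (cat.), MeOH, rt
Reagents that add atoms: meta-chloroperoxybenzoic acid (mCPBA), OOC(=O)c1cccc(Cl)c1
Why: In this Baeyer–Villiger (Dakin-type) oxidation the aryl group, activated by ortho and para oxygen donors, should migrate in preference to hydrogen, and methanolysis of the formate frees the phenol that becomes O1.

Step 3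
Reactants: 4 3,4-dimethoxy-2-(methoxymethoxy)phenol
Product: 5 6-bromo-3,4-dimethoxy-2-(methoxymethoxy)phenol
Conditions: NBS, i-Pr2NH (10 mol %), CH2Cl2, −78 to 0 °C
Reagents that add atoms: N-bromosuccinimide (NBS), O=C1CCC(=O)N1Br
Why: Amine-catalysed electrophilic ortho-bromination of a phenol should deliver bromine from the hydrogen-bonded N-bromoamine to C6, the only free ortho position (the para position is blocked by methoxy), marking the carbon that becomes C4a.

Step 4
Reactants: 6 3-hydroxy-4,5-dimethoxybenzoic acid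
Product: 8 3,4-dimethoxy-5-(methoxymethoxy)benzoic acid, via methoxymethyl ester 7 (not isolated)
Conditions: MOMCl (2.5 equiv), i-Pr2NEt, CH2Cl2, 0 °C to rt; then NaOH, THF/MeOH/H2O, rt; cold 1 M HCl to pH 4
Reagents that add atoms: chloromethyl methyl ether (MOMCl), COCCl
Why: Exhaustive Williamson-type alkylation of phenol and carboxylate, followed by saponification of the labile methoxymethyl ester, should leave only the phenol protected.

Step 5
Reactants: 5 6-bromo-3,4-dimethoxy-2-(methoxymethoxy)phenol; 8 3,4-dimethoxy-5-(methoxymethoxy)benzoic acid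
Product: 9 6-bromo-3,4-dimethoxy-2-(methoxymethoxy)phenyl 3,4-dimethoxy-5-(methoxymethoxy)benzoate
Conditions: EDC·HCl, DMAP, CH2Cl2, rt
Reagents that add atoms: none
Why: Steglich esterification passes the carbodiimide-activated acid through the acylpyridinium ion to the hindered phenol under neutral conditions that spare the MOM ethers, and it forms the O1–C2 bond.

Step 6
Reactants: 9 6-bromo-3,4-dimethoxy-2-(methoxymethoxy)phenyl 3,4-dimethoxy-5-(methoxymethoxy)benzoate
Product: 10 1-bromo-2-({1-[3,4-dimethoxy-5-(methoxymethoxy)phenyl]ethenyl}oxy)-4,5-dimethoxy-3-(methoxymethoxy)benzene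
Conditions: Tebbe reagent Cp2Ti(μ-Cl)(μ-CH2)AlMe2 (toluene solution, 1.5 equiv), pyridine (cat.), THF, −40 °C to rt; 15% aq NaOH; basic Al2O3
Reagents that add atoms: Tebbe reagent Cp2Ti(μ-Cl)(μ-CH2)AlMe2, C[Al-]1(C)C[Ti](C2C=CC=C2)(C2C=CC=C2)[Cl+]1
Why: Tebbe methylenation of an ester carbonyl through an oxatitanacyclobutane, a reaction established for aryl benzoates, should turn C2=O into C2=CH2 (C3) without touching the aryl bromide or the MOM ethers.

Step 7
Reactants: 10 1-bromo-2-({1-[3,4-dimethoxy-5-(methoxymethoxy)phenyl]ethenyl}oxy)-4,5-dimethoxy-3-(methoxymethoxy)benzene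
Product: 13 2-({1-[3,4-dimethoxy-5-(methoxymethoxy)phenyl]ethenyl}oxy)-4,5-dimethoxy-3-(methoxymethoxy)benzaldehyde, via aryllithium 11 (not isolated), via lithium hemiaminal alkoxide 12 (not isolated)
Conditions: n-BuLi (1.1 equiv), THF, −78 °C, 10 min; DMF, −78 to 0 °C; H2O
Reagents that add atoms: N,N-dimethylformamide (DMF), CN(C)C=O
Why: Bromine–lithium exchange at −78 °C is faster than any attack on the enol ether, and Bouveault-type formylation of the aryllithium with DMF should give the aldehyde (C4) after neutral aqueous collapse of the hemiaminal alkoxide, a work-up that the acid-labile enol ether tolerates.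

Step 8
Reactants: 13 2-({1-[3,4-dimethoxy-5-(methoxymethoxy)phenyl]ethenyl}oxy)-4,5-dimethoxy-3-(methoxymethoxy)benzaldehyde
Product: 17 2-[3,4-dimethoxy-5-(methoxymethoxy)phenyl]-6,7-dimethoxy-8-(methoxymethoxy)-4H-chromen-4-one, via acyl radical 14 (not isolated), via C2 radical 15 (not isolated), via oxocarbenium ion 16 (not isolated)
Conditions: t-BuOOH (5.5 M in decane, 3 equiv), Cu(OAc)2 (10 mol %), NaHCO3 (2 equiv), PhCl, 90 °C, argon
Reagents that add atoms: none
Why: Proposed new method: the copper couple cleaves t-BuOOH to the tert-butoxyl radical, which abstracts the weak formyl hydrogen of 13 to give aroyl radical 14; this adds to the CH2 terminus (C3) of the O1–C2(ring B)=CH2 enol ether to form C3–C4 and radical 15 at C2, divalent copper oxidizes 15 to oxocarbenium ion 16 while returning to monovalent copper, and 16 loses a C3 proton to give the pyranone of 17. The closest known reaction types are the t-BuOOH/tetrabutylammonium halide cyclization of 2-aryloxybenzaldehydes to xanthones, the copper/t-BuOOH oxidative acylation of styrenes with aldehydes to enones, and the oxidative acyl-radical cyclization of 2-(allyloxy)benzaldehydes to chroman-4-ones; new here is the addition of a nucleophilic acyl radical to an aryl enol ether. Ring C closes in the 6-endo-trig mode. No stereocentre is formed. The step needs 6-endo over 5-exo closure and abstraction of the formyl hydrogen over all other C–H bonds: 5-exo attack would strike the fully substituted C2 and leave a primary radical, whereas 6-endo attack at the unhindered CH2 gives a radical stabilized by both O1 and ring B, and the formyl C–H is the weakest and most hydridic bond in 13 because the MOM and methoxy C–H bonds are stronger and no benzylic ether C–H is present. Solid NaHCO3 and anhydrous t-BuOOH are meant to keep the acid-labile enol ether from hydrolysing before it cyclizes.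

Step 9
Reactants: 17 2-[3,4-dimethoxy-5-(methoxymethoxy)phenyl]-6,7-dimethoxy-8-(methoxymethoxy)-4H-chromen-4-one
Product: 18 8-hydroxy-2-(3-hydroxy-4,5-dimethoxyphenyl)-6,7-dimethoxy-4H-chromen-4-one
Conditions: 3 M HCl, MeOH, 50 °C
Reagents that add atoms: none
Why: Acid-catalysed acetal exchange with methanol (MOM cleavage) should free both phenols, while the flavone core and its four methyl ethers are stable to dilute HCl.

**Compound list**

1 | 2-hydroxy-3,4-dimethoxybenzaldehyde | COc1ccc(C=O)c(O)c1OC | starting material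
2 | 3,4-dimethoxy-2-(methoxymethoxy)benzaldehyde | COCOc1c(C=O)ccc(OC)c1OC | intermediate
3 | 3,4-dimethoxy-2-(methoxymethoxy)phenyl formate | O=COc1ccc(OC)c(OC)c1OCOC | intermediate
4 | 3,4-dimethoxy-2-(methoxymethoxy)phenol | Oc1ccc(OC)c(OC)c1OCOC | intermediate
5 | 6-bromo-3,4-dimethoxy-2-(methoxymethoxy)phenol | Oc1c(Br)cc(OC)c(OC)c1OCOC | intermediate
6 | 3-hydroxy-4,5-dimethoxybenzoic acid | COc1cc(C(=O)O)cc(O)c1OC | starting material
7 | methoxymethyl 3,4-dimethoxy-5-(methoxymethoxy)benzoate | COCOC(=O)c1cc(OC)c(OC)c(OCOC)c1 | intermediate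
8 | 3,4-dimethoxy-5-(methoxymethoxy)benzoic acid | OC(=O)c1cc(OC)c(OC)c(OCOC)c1 | intermediate
9 | 6-bromo-3,4-dimethoxy-2-(methoxymethoxy)phenyl 3,4-dimethoxy-5-(methoxymethoxy)benzoate | O=C(Oc1c(Br)cc(OC)c(OC)c1OCOC)c1cc(OC)c(OC)c(OCOC)c1 | intermediate
10 | 1-bromo-2-({1-[3,4-dimethoxy-5-(methoxymethoxy)phenyl]ethenyl}oxy)-4,5-dimethoxy-3-(methoxymethoxy)benzene | C=C(Oc1c(Br)cc(OC)c(OC)c1OCOC)c1cc(OC)c(OC)c(OCOC)c1 | intermediate
11 | aryllithium from bromine–lithium exchange of 10 (lithium at the former C–Br carbon) | [Li]c1cc(OC)c(OC)c(OCOC)c1OC(=C)c1cc(OC)c(OC)c(OCOC)c1 | intermediate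
12 | lithium hemiaminal alkoxide, DMF adduct of 11 (racemic) | [Li]OC(N(C)C)c1cc(OC)c(OC)c(OCOC)c1OC(=C)c1cc(OC)c(OC)c(OCOC)c1 | intermediate
13 | 2-({1-[3,4-dimethoxy-5-(methoxymethoxy)phenyl]ethenyl}oxy)-4,5-dimethoxy-3-(methoxymethoxy)benzaldehyde | O=Cc1cc(OC)c(OC)c(OCOC)c1OC(=C)c1cc(OC)c(OC)c(OCOC)c1 | intermediate
14 | aroyl radical of 13 (radical at the former formyl carbon, C4) | O=[C]c1cc(OC)c(OC)c(OCOC)c1OC(=C)c1cc(OC)c(OC)c(OCOC)c1 | intermediate
15 | 2-aryl-4-oxochroman-2-yl radical (radical at C2) | O=C1C[C](c2cc(OC)c(OC)c(OCOC)c2)Oc2c(OCOC)c(OC)c(OC)cc12 | intermediate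
16 | 2-aryl-4-oxochroman-2-ylium (oxocarbenium ion at O1–C2) | O=C1CC(c2cc(OC)c(OC)c(OCOC)c2)=[O+]c2c(OCOC)c(OC)c(OC)cc12 | intermediate
17 | 2-[3,4-dimethoxy-5-(methoxymethoxy)phenyl]-6,7-dimethoxy-8-(methoxymethoxy)-4H-chromen-4-one | COCOc1cc(-c2cc(=O)c3cc(OC)c(OC)c(OCOC)c3o2)cc(OC)c1OC | intermediate
18 | 8-hydroxy-2-(3-hydroxy-4,5-dimethoxyphenyl)-6,7-dimethoxy-4H-chromen-4-one | COc1cc(-c2cc(=O)c3cc(OC)c(OC)c(O)c3o2)cc(O)c1OC | target

**Step count**

Total steps: 9. Longest linear sequence: 8 steps (1, 2, 3, 5, 6, 7, 8, 9 from compound 1).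

**Steps most likely to fail**

Step 8 (proposed new method). The enol ether may be consumed by hydrolysis or by addition of oxygen-centred radicals before the acyl radical closes the ring, or the acyl radical may be intercepted as peracid or perester. The fallback builds the pyranone by a Baker–Venkataraman sequence, sets out from phenol 4 and returns to the route at target 18. Magnesium-phenoxide-directed ortho-formylation of 4 (MgCl2, Et3N, paraformaldehyde, MeCN, reflux) would give 2-hydroxy-4,5-dimethoxy-3-(methoxymethoxy)benzaldehyde F1. Addition of MeMgBr (THF, 0 °C) would give racemic 1-[2-hydroxy-4,5-dimethoxy-3-(methoxymethoxy)phenyl]ethanol F2, and MnO2 (CH2Cl2, rt) would oxidize it to 1-[2-hydroxy-4,5-dimethoxy-3-(methoxymethoxy)phenyl]ethanone F3. Esterification with acid 8 (EDC·HCl, DMAP, CH2Cl2) would give 2-acetyl-4,5-dimethoxy-6-(methoxymethoxy)phenyl 3,4-dimethoxy-5-(methoxymethoxy)benzoate F4. KOH in pyridine at 50 °C would shift the aroyl group from oxygen to the acetyl carbon to give 1-[2-hydroxy-4,5-dimethoxy-3-(methoxymethoxy)phenyl]-3-[3,4-dimethoxy-5-(methoxymethoxy)phenyl]propane-1,3-dione F5. HCl in MeOH at reflux would then cyclodehydrate F5 and remove both MOM groups to give 18.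

Step 7. The aryllithium may add to the neighbouring enol ether or be alkylated by the 1-bromobutane formed, and the enol ether may hydrolyse during work-up. The fallback introduces the carbon by palladium cross-coupling at the alcohol oxidation level, sets out from bromide 10 and returns at aldehyde 13. Stille coupling of 10 with Bu3SnCH2OH (Pd(PPh3)4, dioxane, 100 °C) would give [2-({1-[3,4-dimethoxy-5-(methoxymethoxy)phenyl]ethenyl}oxy)-4,5-dimethoxy-3-(methoxymethoxy)phenyl]methanol F6. MnO2 in CH2Cl2 would oxidize this benzylic alcohol to 13 under neutral conditions.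

Step 3. Bromination may occur para to the MOM ether (at C5) instead of ortho to the hydroxyl, or the p-methoxyphenol may be oxidized towards a quinone. The fallback fixes the position by directed ortho-metalation, sets out from phenol 4 and returns at bromophenol 5. Carbamoylation (ClC(O)NEt2, NaH, THF) would give 3,4-dimethoxy-2-(methoxymethoxy)phenyl N,N-diethylcarbamate F7. Carbamate-directed lithiation at the only free ortho position (s-BuLi, TMEDA, THF, −78 °C) with a BrCCl2CCl2Br quench at that temperature would give 6-bromo-3,4-dimethoxy-2-(methoxymethoxy)phenyl N,N-diethylcarbamate F8. Hydrolysis (NaOH, EtOH/H2O, reflux) would release 5.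

**Further compounds**

F1 | step 8 | 2-hydroxy-4,5-dimethoxy-3-(methoxymethoxy)benzaldehyde | O=Cc1cc(OC)c(OC)c(OCOC)c1O
F2 | step 8 | 1-[2-hydroxy-4,5-dimethoxy-3-(methoxymethoxy)phenyl]ethanol (racemic) | CC(O)c1cc(OC)c(OC)c(OCOC)c1O
F3 | step 8 | 1-[2-hydroxy-4,5-dimethoxy-3-(methoxymethoxy)phenyl]ethanone | CC(=O)c1cc(OC)c(OC)c(OCOC)c1O
F4 | step 8 | 2-acetyl-4,5-dimethoxy-6-(methoxymethoxy)phenyl 3,4-dimethoxy-5-(methoxymethoxy)benzoate | CC(=O)c1cc(OC)c(OC)c(OCOC)c1OC(=O)c1cc(OC)c(OC)c(OCOC)c1
F5 | step 8 | 1-[2-hydroxy-4,5-dimethoxy-3-(methoxymethoxy)phenyl]-3-[3,4-dimethoxy-5-(methoxymethoxy)phenyl]propane-1,3-dione | O=C(CC(=O)c1cc(OC)c(OC)c(OCOC)c1O)c1cc(OC)c(OC)c(OCOC)c1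
F6 | step 7 | [2-({1-[3,4-dimethoxy-5-(methoxymethoxy)phenyl]ethenyl}oxy)-4,5-dimethoxy-3-(methoxymethoxy)phenyl]methanol | OCc1cc(OC)c(OC)c(OCOC)c1OC(=C)c1cc(OC)c(OC)c(OCOC)c1
F7 | step 3 | 3,4-dimethoxy-2-(methoxymethoxy)phenyl N,N-diethylcarbamate | CCN(CC)C(=O)Oc1ccc(OC)c(OC)c1OCOC
F8 | step 3 | 6-bromo-3,4-dimethoxy-2-(methoxymethoxy)phenyl N,N-diethylcarbamate | CCN(CC)C(=O)Oc1c(Br)cc(OC)c(OC)c1OCOC
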